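# Total synthesis proposal for dicitrinone I

**Plan**
- Each half is numbered as an isochromene. Unit A is the quinone methide half, unit B is the isochroman half (primed), and C9 is the bridging CH2. The first cuts are C7–C9 (Michael addition of unit A to an ortho-quinone methide of unit B) and C9–C7' (Mannich reaction). Both halves then reduce to one monomer, decarboxycitrinin, and its C1 hydride adduct.
- The monomer goes back through the lactol and the (3R,4S)-lactone to an open keto ester by cutting O2–C1 and returning C3 to a ketone.
- The enabling feature lies in the benzo ring. The neighbouring carbons C4a and C8a carry both carbon arms of the pyran ring (C4 and C1), with the C5 methyl beside C4a and the C8 oxygen beside C8a. Cutting C4a–C4 and C8a–C1 together leaves a C4a≡C8a aryne and dimethyl methylmalonate.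
- The forward order is: substituted arene, aryne insertion (both arms), side-chain ester to methyl ketone, hydrogenation with lactonisation (pyranone ring), lactol, quinone methide (unit A), isochroman (unit B), aminomethylation, methylene-bridged dimer.
- C4 leaves the insertion racemic. A dynamic kinetic asymmetric hydrogenation sets C3 (R) by catalyst control and selects C4 (S) by Felkin–Anh matching from the equilibrating ketone. Both halves come from this one (3R,4S) monomer, and no later step touches C3 or C4.

Key step: step 5

Remark on the chemistry: the quinone methide half is a vinylogous acid whose 6-hydroxy-8-oxo and 8-hydroxy-6-oxo forms are tautomers, so 19 and 24 are drawn in the form given for the target, and lactol 18 is taken as a mixture of C1 anomers.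

## Route

**Step 1**
Reactants: 1 2-hydroxy-4,6-dimethoxybenzaldehyde
Product: 2 3,5-dimethoxy-2-methylphenol
Conditions: H2 (3 bar), 10% Pd/C, AcOH, rt
Reagents that add atoms: none
Why: Catalytic hydrogenolysis of an electron-rich aryl aldehyde: the formyl group should be hydrogenated to the benzylic alcohol and its C–O bond, labilised by the ortho hydroxy and the ortho/para methoxy groups, cleaved on palladium, which turns the formyl carbon into the future C5 methyl group without touching the ring or the ethers.

**Step 2**
Reactants: 2 3,5-dimethoxy-2-methylphenol
Product: 3 3,5-dimethoxy-2-methylphenyl isopropylcarbamate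
Conditions: i-PrNCO, Et3N (10 mol %), CH2Cl2, rt
Reagents that add atoms: isopropyl isocyanate, CC(C)N=C=O
Why: Amine-catalysed addition of the phenol O–H across the isocyanate (carbamoylation) should give the N–H carbamate, chosen because it is the strongest ortho director on the ring once N-silylated and can later be removed under mild basic conditions.

**Step 3**
Reactants: 3 3,5-dimethoxy-2-methylphenyl isopropylcarbamate
Product: 7 3,5-dimethoxy-2-methyl-6-(trimethylsilyl)phenyl isopropylcarbamate, via N-silyl carbamate 4 (not isolated), via C6 aryllithium 5 (not isolated), via N-silyl C6-silyl carbamate 6 (not isolated)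
Conditions: TBSOTf, TMEDA, Et2O, 0 °C to rt; n-BuLi (2 equiv), TMEDA, −78 °C; TMSCl, −78 °C to rt; aq NaHSO4
Reagents that add atoms: chlorotrimethylsilane, C[Si](C)(C)Cl
Why: Directed ortho-metalation with transient N-silyl protection of the carbamate: the C–H at the future C8a is flanked by the carbamate and a methoxy group, is acidified by two cooperating directors and should be lithiated in preference to the C–H between the two methoxy groups and to the benzylic methyl, TMSCl then traps the aryllithium, and the labile N–Si bond is hydrolysed in the acidic work-up.

**Step 4**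
Reactants: 7 3,5-dimethoxy-2-methyl-6-(trimethylsilyl)phenyl isopropylcarbamate
Product: 9 3,5-dimethoxy-2-methyl-6-(trimethylsilyl)phenyl trifluoromethanesulfonate, via silylphenol 8 (not isolated)
Conditions: Et2NH, DBU, MeCN, 40 °C; then PhNTf2, rt to 40 °C
Reagents that add atoms: N-phenylbis(trifluoromethanesulfonimide), O=S(=O)(N(c1ccccc1)S(=O)(=O)C(F)(F)F)C(F)(F)F
Why: DBU should trigger E1cB loss of isopropyl isocyanate from the N–H carbamate, diethylamine scavenges it as the urea, and the phenoxide is O-sulfonylated in the same flask by PhNTf2 (the standard one-pot carbamate-to-triflate sequence for ortho-silylaryl triflates), so the protodesilylation-prone silylphenol is never isolated.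

**Step 5**
Reactants: 9 3,5-dimethoxy-2-methyl-6-(trimethylsilyl)phenyl trifluoromethanesulfonate; 10 dimethyl methylmalonate
Product: 13 methyl 2,4-dimethoxy-6-(1-methoxy-1-oxopropan-2-yl)-5-methylbenzoate (racemic at C4), via 3,5-dimethoxy-6-methylbenzyne 11 (not isolated), via caesium benzocyclobutenoxide 12 (not isolated)
Conditions: CsF (3 equiv), 10 (1.5 equiv), MeCN (0.1 M), 80 °C
Reagents that add atoms: none
Why: Fluoride attacks silicon of 9 and triflate leaves to give aryne 11 (C4a≡C8a), the caesium enolate of 10 adds through carbon to C4a, the C8a aryl anion closes 4-exo-trig onto one of the two equivalent ester carbonyls to give benzocyclobutenoxide 12, and retro-Claisen-type cleavage of the strained C4–C1 bond leaves the C8a benzoate and the C4 ester enolate, which is protonated by further 10. The closest known reaction type is the fluoride-induced acyl-alkylation of arynes, that is the formal insertion of an aryne into the C–C(=O) sigma bond of beta-keto esters and malonates. No ring of the target is closed here, since the only ring formed is the transient four-membered one, which opens again in the same step. The one new stereocentre, C4, arises by uncontrolled protonation and is racemic, which is harmless because it is equilibrated and selected in step 8. The step needs regioselective attack at C4a, and the C8 methoxy group next to C8a secures it by withdrawing inductively and distorting the aryne so that C4a is the more linear and more electrophilic terminus while the charge develops at C8a beside the C–O bond, an effect that dominates 3-alkoxyarynes and should outweigh the modest steric bias of the C5 methyl. Insertion is favoured over plain alpha-arylation because the quaternary adduct has no acidic C–H to quench the aryl anion internally and holds two ester carbonyls against it.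

**Step 6**
Reactants: 13 methyl 2,4-dimethoxy-6-(1-methoxy-1-oxopropan-2-yl)-5-methylbenzoate
Product: 14 methyl 2,4-dimethoxy-6-{1-[methoxy(methyl)amino]-1-oxopropan-2-yl}-5-methylbenzoate (racemic)
Conditions: MeNH(OMe)·HCl, i-PrMgCl, THF, −20 to 0 °C
Reagents that add atoms: N,O-dimethylhydroxylamine hydrochloride, CNOC.Cl
Why: Weinreb amide synthesis by ester aminolysis with the chloromagnesium amide: only the side-chain ester should react, because the benzoate carbonyl is shielded by two ortho substituents and deactivated by the ortho and para methoxy donors.

**Step 7**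
Reactants: 14 methyl 2,4-dimethoxy-6-{1-[methoxy(methyl)amino]-1-oxopropan-2-yl}-5-methylbenzoate
Product: 15 methyl 2,4-dimethoxy-5-methyl-6-(3-oxobutan-2-yl)benzoate (racemic)
Conditions: MeMgBr, THF, 0 °C; aq NH4Cl
Reagents that add atoms: methylmagnesium bromide, C[Mg]Br
Why: Weinreb ketone synthesis: MeMgBr adds once to give a magnesium-chelated tetrahedral intermediate that collapses to the methyl ketone only on work-up, and the hindered benzoate is left alone at 0 °C.

**Step 8**
Reactants: 15 methyl 2,4-dimethoxy-5-methyl-6-(3-oxobutan-2-yl)benzoate
Product: 17 (3R,4S)-6,8-dimethoxy-3,4,5-trimethylisochroman-1-one, via hydroxy ester 16 (not isolated)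
Conditions: RuCl2[(S)-xylbinap][(S)-daipen] (1 mol %), t-BuOK (20 mol %), H2 (30 bar), i-PrOH, 30 °C; then TsOH·H2O (5 mol %), CH2Cl2, rt
Reagents that add atoms: none
Why: Noyori asymmetric hydrogenation run as a dynamic kinetic resolution of a configurationally labile alpha-aryl ketone: t-BuOK interconverts the C4 epimers through the enolate, the (S,S) catalyst (the one that gives (R)-carbinols from aryl and sec-alkyl methyl ketones) sets C3 as R and consumes the (4S)-ketone faster because there its facial preference coincides with Felkin–Anh attack anti to the bulky aryl group, and the C3 oxygen is then acylated by the neighbouring benzoate (lactonisation with retention at C3) to give the trans (3R,4S) lactone.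

**Step 9**
Reactants: 17 (3R,4S)-6,8-dimethoxy-3,4,5-trimethylisochroman-1-one
Product: 18 (3R,4S)-6,8-dimethoxy-3,4,5-trimethylisochroman-1-ol (C1 anomers)
Conditions: i-Bu2AlH (1.2 equiv), CH2Cl2, −78 °C; aq potassium sodium tartrate
Reagents that add atoms: none
Why: Partial lactone reduction with i-Bu2AlH: the aluminium lactolate is stable at −78 °C so that reduction should stop at the lactol, C3 and C4 are not involved, and the new C1 centre is an inconsequential anomeric mixture that is erased in step 10.

**Step 10**
Reactants: 18 (3R,4S)-6,8-dimethoxy-3,4,5-trimethylisochroman-1-ol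
Product: 19 (3R,4S)-6-hydroxy-3,4,5-trimethyl-3,4-dihydro-8H-isochromen-8-one (decarboxycitrinin)
Conditions: BBr3 (4 equiv), CH2Cl2, −78 to 0 °C; then H2O
Reagents that add atoms: none
Why: Aryl methyl ether cleavage with BBr3: the Lewis acid ionises the lactol to a C1 oxocarbenium ion that is an O-methylated quinone methide, bromide removes both activated methyl groups by SN2 attack, and hydrolysis of the boron chelate should release the 6,8-dihydroxy lactol, which loses water spontaneously to the citrinin-type quinone methide with C3 and C4 untouched.

**Step 11**
Reactants: 19 decarboxycitrinin (about half of the material)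
Product: 20 (3R,4S)-3,4,5-trimethylisochroman-6,8-diol
Conditions: NaBH4, EtOH, 0 °C; aq NH4Cl
Reagents that add atoms: none
Why: Conjugate hydride addition of NaBH4 to the electrophilic C1 terminus of the quinone methide, driven by rearomatisation and known for citrinin-type quinone methides, should give the isochroman-6,8-diol without touching C3 or C4.

**Step 12**
Reactants: 20 (3R,4S)-3,4,5-trimethylisochroman-6,8-diol
Product: 21 (3R,4S)-7-[(dimethylamino)methyl]-3,4,5-trimethylisochroman-6,8-diol
Conditions: aq HCHO and aq Me2NH (premixed, 3 equiv each), EtOH, 0 °C to rt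
Reagents that add atoms: formaldehyde, C=O; dimethylamine, CNC
Why: Mannich reaction (phenol aminomethylation): C7' is the only free ring carbon and lies between both hydroxy groups, so the iminium ion can attack only there, and the premixed excess of amine and formaldehyde keeps the product from condensing with unreacted 20.

**Step 13**
Reactants: 21 (3R,4S)-7-[(dimethylamino)methyl]-3,4,5-trimethylisochroman-6,8-diol; 19 decarboxycitrinin
Product: 24 dicitrinone I, via ammonium iodide 22 (not isolated), via ortho-quinone methide 23 (not isolated)
Conditions: MeI (1.05 equiv), MeCN, rt, concentrate; then 19 (1.2 equiv), NaOAc, MeCN, 40 °C; pH 5 buffer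
Reagents that add atoms: none
Why: Quaternisation turns the amine of the Mannich base into a leaving group that a weak base expels at low temperature to give the ortho-quinone methide, and the vinylogous acid of 19 should add through its nucleophilic C7 in a Michael addition that rearomatises unit B (the established Mannich-base route to unsymmetrical methylene-bridged phenol and 1,3-dicarbonyl dimers), with no stereocentre formed or disturbed.

## Compound list

1 | 2-hydroxy-4,6-dimethoxybenzaldehyde | COc1cc(O)c(C=O)c(OC)c1 | starting material
2 | 3,5-dimethoxy-2-methylphenol | COc1cc(O)c(C)c(OC)c1 | intermediate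
3 | 3,5-dimethoxy-2-methylphenyl isopropylcarbamate | COc1cc(OC(=O)NC(C)C)c(C)c(OC)c1 | intermediate
4 | 3,5-dimethoxy-2-methylphenyl N-(tert-butyldimethylsilyl)-N-isopropylcarbamate | COc1cc(OC(=O)N(C(C)C)[Si](C)(C)C(C)(C)C)c(C)c(OC)c1 | intermediate
5 | 6-lithio derivative of 4 (lithium between carbamate and methoxy group) | COc1cc(OC)c(C)c(OC(=O)N(C(C)C)[Si](C)(C)C(C)(C)C)c1[Li] | intermediate
6 | 3,5-dimethoxy-2-methyl-6-(trimethylsilyl)phenyl N-(tert-butyldimethylsilyl)-N-isopropylcarbamate | COc1cc(OC)c(C)c(OC(=O)N(C(C)C)[Si](C)(C)C(C)(C)C)c1[Si](C)(C)C | intermediate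
7 | 3,5-dimethoxy-2-methyl-6-(trimethylsilyl)phenyl isopropylcarbamate | COc1cc(OC)c(C)c(OC(=O)NC(C)C)c1[Si](C)(C)C | intermediate
8 | 3,5-dimethoxy-2-methyl-6-(trimethylsilyl)phenol | COc1cc(OC)c(C)c(O)c1[Si](C)(C)C | intermediate
9 | 3,5-dimethoxy-2-methyl-6-(trimethylsilyl)phenyl trifluoromethanesulfonate | COc1cc(OC)c([Si](C)(C)C)c(OS(=O)(=O)C(F)(F)F)c1C | intermediate
10 | dimethyl methylmalonate | COC(=O)C(C)C(=O)OC | starting material
11 | 3,5-dimethoxy-6-methylbenzyne (1,2-didehydro-3,5-dimethoxy-6-methylbenzene) | COC1=CC(OC)=C(C)C#C1 | intermediate
12 | caesium salt of methyl 8-hydroxy-2,4,8-trimethoxy-5,7-dimethylbicyclo[4.2.0]octa-1,3,5-triene-7-carboxylate (benzocyclobutenoxide) | COC(=O)C1(C)c2c(C)c(OC)cc(OC)c2C1([O-])OC.[Cs+] | intermediate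
13 | methyl 2,4-dimethoxy-6-(1-methoxy-1-oxopropan-2-yl)-5-methylbenzoate, racemic at C4 | COC(=O)C(C)c1c(C)c(OC)cc(OC)c1C(=O)OC | intermediate
14 | methyl 2,4-dimethoxy-6-{1-[methoxy(methyl)amino]-1-oxopropan-2-yl}-5-methylbenzoate, racemic | CON(C)C(=O)C(C)c1c(C)c(OC)cc(OC)c1C(=O)OC | intermediate
15 | methyl 2,4-dimethoxy-5-methyl-6-(3-oxobutan-2-yl)benzoate, racemic | CC(=O)C(C)c1c(C)c(OC)cc(OC)c1C(=O)OC | intermediate
16 | methyl 2,4-dimethoxy-6-[(2S,3R)-3-hydroxybutan-2-yl]-5-methylbenzoate | O[C@H](C)[C@@H](C)c1c(C)c(OC)cc(OC)c1C(=O)OC | intermediate
17 | (3R,4S)-6,8-dimethoxy-3,4,5-trimethylisochroman-1-one (trans lactone) | O=C1O[C@H](C)[C@@H](C)c2c(C)c(OC)cc(OC)c21 | intermediate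
18 | (3R,4S)-6,8-dimethoxy-3,4,5-trimethylisochroman-1-ol, C1 anomers | OC1O[C@H](C)[C@@H](C)c2c(C)c(OC)cc(OC)c21 | intermediate
19 | (3R,4S)-6-hydroxy-3,4,5-trimethyl-3,4-dihydro-8H-isochromen-8-one (decarboxycitrinin) | CC1=C2C(=CO[C@H](C)[C@H]2C)C(=O)C=C1O | intermediate
20 | (3R,4S)-3,4,5-trimethylisochroman-6,8-diol | C1O[C@H](C)[C@@H](C)c2c(C)c(O)cc(O)c21 | intermediate
21 | (3R,4S)-7-[(dimethylamino)methyl]-3,4,5-trimethylisochroman-6,8-diol | C1O[C@H](C)[C@@H](C)c2c(C)c(O)c(CN(C)C)c(O)c21 | intermediate
22 | [(3R,4S)-6,8-dihydroxy-3,4,5-trimethylisochroman-7-yl]-N,N,N-trimethylmethanaminium iodide | C1O[C@H](C)[C@@H](C)c2c(C)c(O)c(C[N+](C)(C)C)c(O)c21.[I-] | intermediate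
23 | (3R,4S)-8-hydroxy-3,4,5-trimethyl-7-methylidene-3,4-dihydro-1H-isochromen-6(7H)-one (ortho-quinone methide of unit B) | C=C1C(=O)C(C)=C2C(=C1O)CO[C@H](C)[C@H]2C | intermediate
24 | dicitrinone I, (3R,4S)-7-{[(3R,4S)-6,8-dihydroxy-3,4,5-trimethylisochroman-7-yl]methyl}-6-hydroxy-3,4,5-trimethyl-3,4-dihydro-8H-isochromen-8-one | CC1=C2C(=CO[C@H](C)[C@H]2C)C(=O)C(Cc2c(O)c(C)c3c(c2O)CO[C@H](C)[C@H]3C)=C1O | target

## Step count and risks

Total step count: 13. Longest linear sequence: 13 steps (1 to 24). Compound 19 is the branch point and enters step 13 a second time as the nucleophile.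

**Steps most likely to fail**

**1. Step 5 (aryne insertion).**
- The C8a aryl anion may be protonated before it reaches an ester carbonyl, which gives plain alpha-arylation.
- The tertiary carbanion may add slowly next to the C5 methyl, so the aryne is lost to side reactions.
- Regiocontrol may erode.

Fallback, from 9 back to 13: the same aryne 11 is generated with CsF in MeCN in the presence of dimethyl malonate, the smaller malonate partner for this insertion. This should give the homophthalate methyl 2,4-dimethoxy-6-(2-methoxy-2-oxoethyl)-5-methylbenzoate F1. The C4 methyl group is then introduced separately. The arylacetate position is deprotonated with LiN(SiMe3)2 (THF, −78 °C) and alkylated with MeI, which rejoins the route at 13.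

**2. Step 8 (dynamic kinetic hydrogenation).**
- Epimerisation at C4 may be slower than hydrogenation, so the mismatched enantiomer is reduced as well and selectivity is poor.
- Base-induced intramolecular Claisen condensation onto the benzoate may consume the alkoxide.
- Facial discrimination between the methyl and sec-alkyl flanks may be incomplete.

Fallback, from 15 back to 17: the ketone is resolved kinetically and the unwanted enantiomer is racemised outside the reduction flask. A Corey–Bakshi–Shibata reduction is run with (S)-Me-CBS oxazaborolidine (catalytic) and about half an equivalent of hydride from BH3·SMe2 (toluene, −20 °C). It should reduce only the matched (4S)-ketone, where catalyst preference and Felkin–Anh bias reinforce each other, to hydroxy ester 16. Catalytic TsOH closes 16 to 17. The unreacted methyl 2,4-dimethoxy-5-methyl-6-[(2R)-3-oxobutan-2-yl]benzoate F2 is separated by chromatography, returned to racemic 15 with DBU in warm toluene, and recycled.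

**3. Step 13 (union of the halves).**
- Amine or acetate may add reversibly at C1, and the quinone methide partner may condense with itself.
- O-alkylation may compete with C-alkylation at C7.
- The ortho-quinone methide may oligomerise.

Fallback, from 20 back to 24: the bridge is built first between two identical, robust isochroman halves, and the oxidation level of unit A is adjusted last. Condensation of 20 with half an equivalent of aqueous formaldehyde (catalytic TsOH, EtOH, rt) should give 7,7'-methylenebis[(3R,4S)-3,4,5-trimethylisochroman-6,8-diol] F3. Slightly less than one equivalent of DDQ (CH2Cl2, 0 °C) then abstracts hydride from one C1–H. That bond is held in line with the arene pi system and flanked by O2, whereas the bridging CH2 sits between two twisted di-ortho-substituted rings. Loss of a phenolic proton gives 24 directly, and unreacted F3 is recovered and resubmitted.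

## Further compounds

F1 | step 5 | methyl 2,4-dimethoxy-6-(2-methoxy-2-oxoethyl)-5-methylbenzoate | COC(=O)Cc1c(C)c(OC)cc(OC)c1C(=O)OC
F2 | step 8 | methyl 2,4-dimethoxy-5-methyl-6-[(2R)-3-oxobutan-2-yl]benzoate | CC(=O)[C@H](C)c1c(C)c(OC)cc(OC)c1C(=O)OC
F3 | step 13 | 7,7'-methylenebis[(3R,4S)-3,4,5-trimethylisochroman-6,8-diol] | C1O[C@H](C)[C@@H](C)c2c(C)c(O)c(Cc3c(O)c(C)c4c(c3O)CO[C@H](C)[C@H]4C)c(O)c21
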